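**Retrosynthetic overview**

1. Target ⇐ macrocyclic diol-ketone (two acetylations; acid unmasking of a C10 ketal and two silyl ethers) ⇐ macrocyclic C1 boronic ester (Zweifel isopropenylation, retention).
2. The only ring, the 14-membered carbocycle, is formed by ring contraction: a C2 alkyllithium closes onto the boron of a C1 α-carbamoyloxy boronate (15-membered cyclic boronate complex); a 1,2-shift of C2 from B to C1 then makes the C1–C2 bond and expels boron from the ring.
3. Open chain ⇐ C9–C10 ketone union: C9 organolithium + cis-γ-lactone (C10–C13, carrying the C14–C1 carbamate arm).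
4. Lactone ⇐ but-3-en-1-ol + cis-but-2-ene (syn-crotylation sets C12/C13). Bromide ⇐ (S)-3-bromo-2-methylpropan-1-ol (C8) + acetaldehyde hydrazone + trans-but-2-ene (anti-crotylation sets C4/C5).
5. C1 is set by (−)-sparteine lithiation–borylation, inverted in the ring contraction and retained in the Zweifel step.

Assumption: locants C1–C14 are the ring carbons in the order of the given SMILES (C1 bears isopropenyl, then C2, C3 …); the target is (1S,4R,5S,8S,12R,13R), and these locants are used for all intermediates.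

**Route**

Step 1
Reactants: 1 but-3-en-1-ol
Product: 2 but-3-en-1-yl N,N-diisopropylcarbamate
Conditions: NaH, i-Pr2NCOCl, THF, 0 °C → reflux
Reagents that add atoms: N,N-diisopropylcarbamoyl chloride, ClC(=O)N(C(C)C)C(C)C
Why: Carbamoylation of the sodium alkoxide installs the Hoppe carbamate that later directs lithiation at C1 and serves as the leaving group; no stereocentre.

Step 2
Reactants: 2 but-3-en-1-yl N,N-diisopropylcarbamate
Product: 4 3-oxopropyl N,N-diisopropylcarbamate, via secondary ozonide 3 (not isolated)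
Conditions: O3, CH2Cl2, −78 °C; then Me2S, −78 °C → rt
Reagents that add atoms: ozone, [O-][O+]=O
Why: Ozonolysis with reductive work-up cleaves the terminal alkene to the C13 aldehyde; the carbamate is inert.

Step 3
Reactants: 4 3-oxopropyl N,N-diisopropylcarbamate; 5 cis-but-2-ene
Product: 9 (3R,4R)-3-hydroxy-4-methylhex-5-en-1-yl N,N-diisopropylcarbamate, via (Z)-crotylpotassium 6 (not isolated), via (Z)-crotylborane 7 (not isolated), via borinate 8 (not isolated)
Conditions: 5, n-BuLi, KOt-Bu, THF, −78 → −45 °C; (−)-Ipc2BOMe, −78 °C; BF3·OEt2; 4, −78 °C; then NaOH, H2O2, 0 °C → rt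
Reagents that add atoms: none
Why: Brown asymmetric crotylboration: the (Z)-crotylborane reacts through a closed chair transition state to give the syn C12-Me/C13-OH pair, and the (+)-α-pinene-derived Ipc groups select the aldehyde face that gives 12R,13R.

Step 4
Reactants: 9 (3R,4R)-3-hydroxy-4-methylhex-5-en-1-yl N,N-diisopropylcarbamate
Product: 11 (3R,4R)-3,6-dihydroxy-4-methylhexyl N,N-diisopropylcarbamate, via bis(9-BBN) adduct 10 (not isolated)
Conditions: 9-BBN (2.2 equiv), THF, 0 °C → rt; then NaOH, H2O2, 0 °C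
Reagents that add atoms: hydrogen peroxide, OO
Why: Anti-Markovnikov hydroboration–oxidation of the monosubstituted alkene gives the primary C10 alcohol without touching a stereocentre.

Step 5
Reactants: 11 (3R,4R)-3,6-dihydroxy-4-methylhexyl N,N-diisopropylcarbamate
Product: 12 2-[(2R,3R)-3-methyl-5-oxooxolan-2-yl]ethyl N,N-diisopropylcarbamate
Conditions: TEMPO (cat.), PhI(OAc)2, CH2Cl2, rt
Reagents that add atoms: none
Why: Oxidative lactonisation of the 1,4-diol (TEMPO oxidation of the primary alcohol, lactol formation with the C13 hydroxyl, second oxidation) gives the cis-γ-lactone with C12/C13 unchanged.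

Step 6
Reactants: 13 (S)-3-bromo-2-methylpropan-1-ol
Product: 14 (S)-3-bromo-2-methylpropyl trifluoromethanesulfonate
Conditions: Tf2O, 2,6-lutidine, CH2Cl2, −78 °C
Reagents that add atoms: trifluoromethanesulfonic anhydride, O=S(=O)(OS(=O)(=O)C(F)(F)F)C(F)(F)F
Why: O-Sulfonylation makes the alcohol carbon (C7) far more electrophilic than the bromide carbon (C9), so the two ends are differentiated; C8 is not involved.

Step 7
Reactants: 14 (S)-3-bromo-2-methylpropyl trifluoromethanesulfonate; 15 acetaldehyde N,N-dimethylhydrazone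
Product: 18 (S)-5-bromo-4-methylpentanal, via lithiated hydrazone 16 (not isolated), via alkylated hydrazone 17 (not isolated)
Conditions: 15, LDA, THF, 0 °C; 14, −78 → −40 °C; then aq. oxalic acid, Et2O, rt
Reagents that add atoms: water, O
Why: Aza-enolate alkylation (Corey–Enders hydrazone alkylation) displaces the triflate chemoselectively over the bromide, and mild hydrolysis unmasks the C5 aldehyde; C8 is untouched.

Step 8
Reactants: 18 (S)-5-bromo-4-methylpentanal; 19 trans-but-2-ene
Product: 23 (3R,4S,7S)-8-bromo-3,7-dimethyloct-1-en-4-ol, via (E)-crotylpotassium 20 (not isolated), via (E)-crotylborane 21 (not isolated), via borinate 22 (not isolated)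
Conditions: 19, n-BuLi, KOt-Bu, THF, −78 → −45 °C; (+)-Ipc2BOMe, −78 °C; BF3·OEt2; 18, −78 °C; then NaBO3·4H2O, THF/H2O, rt
Reagents that add atoms: none
Why: Brown asymmetric crotylboration: the (E)-crotylborane gives the anti C4-Me/C5-OH pair through the chair transition state, and the (−)-α-pinene-derived Ipc groups deliver 4R,5S regardless of the remote C8 centre.

Step 9
Reactants: 23 (3R,4S,7S)-8-bromo-3,7-dimethyloct-1-en-4-ol; 12 2-[(2R,3R)-3-methyl-5-oxooxolan-2-yl]ethyl N,N-diisopropylcarbamate
Product: 26 (3R,4R,8S,11S,12R)-3,11-dihydroxy-4,8,12-trimethyl-6-oxotetradec-13-en-1-yl N,N-diisopropylcarbamate, via dilithio species 24 (not isolated), via lithium lactolate 25 (not isolated)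
Conditions: 23, t-BuLi (3.1 equiv), Et2O, −78 °C; then 12, −78 °C; aq. NH4Cl
Reagents that add atoms: none
Why: O-Deprotonation and bromine–lithium exchange give a primary alkyllithium whose single addition to the γ-lactone (nucleophilic acyl substitution halted at the tetrahedral lactolate) forms the C9–C10 bond and, on work-up, the C10 ketone; no stereocentre is formed.

Step 10
Reactants: 26 (3R,4R,8S,11S,12R)-3,11-dihydroxy-4,8,12-trimethyl-6-oxotetradec-13-en-1-yl N,N-diisopropylcarbamate
Product: 27 bis-TBS ether of 26 (OTBS at C5 and C13; free C10 ketone)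
Conditions: TBSOTf, 2,6-lutidine, CH2Cl2, −78 → 0 °C
Reagents that add atoms: tert-butyldimethylsilyl trifluoromethanesulfonate, CC(C)(C)[Si](C)(C)OS(=O)(=O)C(F)(F)F
Why: Silylation of both secondary alcohols (the open hydroxy-ketone form is drained from its hemiketal equilibrium) protects C5–OH and C13–OH against the organolithium steps.

Step 11
Reactants: 27 bis-TBS ether of 26
Product: 28 C10 ethylene ketal (1,3-dioxolane) of 27
Conditions: TMSOCH2CH2OTMS, TMSOTf (cat.), CH2Cl2, −78 → −20 °C
Reagents that add atoms: 1,2-bis(trimethylsilyloxy)ethane, C[Si](C)(C)OCCO[Si](C)(C)C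
Why: Noyori ketalisation under aprotic conditions masks the C10 ketone without disturbing silyl ethers, carbamate or alkene.

Step 12
Reactants: 28 C10 ethylene ketal of 27
Product: 30 (1S)-α-carbamoyloxy pinacol boronate (Bpin and OCb both on C1), via (S)-α-lithiocarbamate 29 (not isolated)
Conditions: s-BuLi, (−)-sparteine, Et2O, −78 °C, 5 h; then i-PrOBpin, −78 °C → rt
Reagents that add atoms: 2-isopropoxy-4,4,5,5-tetramethyl-1,3,2-dioxaborolane, CC(C)OB1OC(C)(C)C(C)(C)O1
Why: Hoppe asymmetric deprotonation: s-BuLi/(−)-sparteine removes the pro-S hydrogen at C1 and the configurationally stable lithiated carbamate is borylated with retention, setting C1 (S) under reagent control.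

Step 13
Reactants: 30 (1S)-α-carbamoyloxy pinacol boronate
Product: 32 primary iodide (terminal alkene of 30 converted into C3H2–C2H2–I), via alkylzirconocene 31 (not isolated)
Conditions: Cp2Zr(H)Cl, THF, rt; then I2, 0 °C
Reagents that add atoms: iodine, II
Why: Hydrozirconation places Zr on the terminal carbon C2 and iodinolysis of the C–Zr bond gives the primary iodide (net anti-Markovnikov hydroiodination); boronate, carbamate, ketal and silyl ethers are tolerated.

Step 14
Reactants: 32 primary iodide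
Product: 35 (1S,4R,5S,8S,12R,13R)-macrocyclic boronic ester (cyclotetradecane: Bpin at C1; Me at C4/C8/C12; OTBS at C5/C13; ethylene ketal at C10), via alkyllithium 33 (not isolated), via cyclic boronate complex 34 (not isolated)
Conditions: t-BuLi (2.1 equiv) added to 32 (1 mM, Et2O/pentane), −100 → −78 °C; then MgBr2·OEt2, −78 → 35 °C
Reagents that add atoms: none
Why: Proposed new method: ring-contractive macrocyclisation by 1,2-metalate shift — iodine–lithium exchange of the primary iodide should outrun attack of t-BuLi on the α-branched pinacol boronate, the C2 alkyllithium then adds irreversibly to boron and at 1 mM should close the 15-membered cyclic boronate complex rather than oligomerise, and Mg(II) triggers antiperiplanar migration of C2 from boron to C1 with loss of carbamate, which forms the C1–C2 bond with inversion at C1, expels boron from the ring and leaves the 14-membered carbocycle with Bpin on (1S)-C1; the closest known chemistry is the intermolecular Hoppe/Matteson-type 1,2-metalate rearrangement of α-carbamoyloxy boronates with Grignard or organolithium reagents and the ring contraction of small cyclic boronate complexes generated by halogen–lithium exchange, neither of which has been shown for a macrocycle.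

Step 15
Reactants: 35 macrocyclic boronic ester; 36 2-bromopropene
Product: 39 (1S,4R,5S,8S,12R,13R)-macrocyclic isopropenyl compound (as 35 but isopropenyl at C1), via isopropenyllithium 37 (not isolated), via alkenylboronate complex 38 (not isolated)
Conditions: 36, t-BuLi, THF, −78 °C; 35, −78 °C; I2, MeOH, −78 °C; NaOMe, −78 °C → rt
Reagents that add atoms: none
Why: Zweifel olefination: iodine triggers a 1,2-shift of C1 from boron to the alkenyl carbon with retention and anti-elimination of boron and iodide gives the isopropenyl group, completing (1S)-C1.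

Step 16
Reactants: 39 macrocyclic isopropenyl compound
Product: 40 (1S,4R,5S,8S,12R,13R)-5,13-dihydroxy-4,8,12-trimethyl-1-(prop-1-en-2-yl)cyclotetradecan-10-one (target locants)
Conditions: 2 M aq. HCl, THF, rt → 40 °C
Reagents that add atoms: water, O
Why: Acid hydrolysis removes the dioxolane and both TBS ethers in one operation; no stereocentre can epimerise because none is α to the ketone.

Step 17
Reactants: 40 dihydroxy ketone
Product: 41 CNP0328624.1
Conditions: Ac2O, pyridine, DMAP (cat.), CH2Cl2, rt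
Reagents that add atoms: acetic anhydride, CC(=O)OC(C)=O
Why: DMAP-catalysed acylation of the two secondary alcohols (any transannular hemiketal is drained through the open form) gives the diacetate with all six stereocentres intact.

**Compound list**

1 | but-3-en-1-ol | C=CCCO | starting material
2 | but-3-en-1-yl N,N-diisopropylcarbamate | C=CCCOC(=O)N(C(C)C)C(C)C | intermediate
3 | 2-(1,2,4-trioxolan-3-yl)ethyl N,N-diisopropylcarbamate (secondary ozonide, not isolated) | C1(CCOC(=O)N(C(C)C)C(C)C)OCOO1 | intermediate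
4 | 3-oxopropyl N,N-diisopropylcarbamate | O=CCCOC(=O)N(C(C)C)C(C)C | intermediate
5 | cis-but-2-ene | C/C=C\C | starting material
6 | (Z)-but-2-enylpotassium (not isolated) | C/C=C\C[K] | intermediate
7 | B-[(Z)-but-2-enyl]diisopinocampheylborane, Ipc from (+)-α-pinene (not isolated) | C/C=C\CB([C@@H]1C[C@@H]2C[C@H]([C@H]1C)C2(C)C)[C@@H]1C[C@@H]2C[C@H]([C@H]1C)C2(C)C | intermediate
8 | diisopinocampheylborinate of 9 (not isolated) | C=C[C@@H](C)[C@H](OB([C@@H]1C[C@@H]2C[C@H]([C@H]1C)C2(C)C)[C@@H]1C[C@@H]2C[C@H]([C@H]1C)C2(C)C)CCOC(=O)N(C(C)C)C(C)C | intermediate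
9 | (3R,4R)-3-hydroxy-4-methylhex-5-en-1-yl N,N-diisopropylcarbamate (syn; C12 R, C13 R) | C=C[C@@H](C)[C@H](O)CCOC(=O)N(C(C)C)C(C)C | intermediate
10 | 6-C,3-O-bis(9-borabicyclo[3.3.1]non-9-yl) adduct of 9 (not isolated) | B1(C2CCCC1CCC2)CC[C@@H](C)[C@H](OB1C2CCCC1CCC2)CCOC(=O)N(C(C)C)C(C)C | intermediate
11 | (3R,4R)-3,6-dihydroxy-4-methylhexyl N,N-diisopropylcarbamate | OCC[C@@H](C)[C@H](O)CCOC(=O)N(C(C)C)C(C)C | intermediate
12 | 2-[(2R,3R)-3-methyl-5-oxooxolan-2-yl]ethyl N,N-diisopropylcarbamate (cis-lactone) | O=C1C[C@@H](C)[C@H](O1)CCOC(=O)N(C(C)C)C(C)C | intermediate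
13 | (S)-3-bromo-2-methylpropan-1-ol | OC[C@H](C)CBr | starting material
14 | (S)-3-bromo-2-methylpropyl trifluoromethanesulfonate | FC(F)(F)S(=O)(=O)OC[C@H](C)CBr | intermediate
15 | acetaldehyde N,N-dimethylhydrazone | C/C=N/N(C)C | starting material
16 | lithiated acetaldehyde N,N-dimethylhydrazone (aza-enolate, not isolated) | [Li]C/C=N/N(C)C | intermediate
17 | (E)-1-[(4S)-5-bromo-4-methylpentylidene]-2,2-dimethylhydrazine (not isolated) | CN(C)/N=C/CC[C@H](C)CBr | intermediate
18 | (S)-5-bromo-4-methylpentanal | O=CCC[C@H](C)CBr | intermediate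
19 | trans-but-2-ene | C/C=C/C | starting material
20 | (E)-but-2-enylpotassium (not isolated) | C/C=C/C[K] | intermediate
21 | B-[(E)-but-2-enyl]diisopinocampheylborane, Ipc from (−)-α-pinene (not isolated) | C/C=C/CB([C@H]1C[C@H]2C[C@@H]([C@@H]1C)C2(C)C)[C@H]1C[C@H]2C[C@@H]([C@@H]1C)C2(C)C | intermediate
22 | diisopinocampheylborinate of 23 (not isolated) | C=C[C@@H](C)[C@@H](OB([C@H]1C[C@H]2C[C@@H]([C@@H]1C)C2(C)C)[C@H]1C[C@H]2C[C@@H]([C@@H]1C)C2(C)C)CC[C@H](C)CBr | intermediate
23 | (3R,4S,7S)-8-bromo-3,7-dimethyloct-1-en-4-ol (anti; C4 R, C5 S, C8 S) | C=C[C@@H](C)[C@@H](O)CC[C@H](C)CBr | intermediate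
24 | O,C-dilithio derivative of 23 (lithium alkoxide and C9 alkyllithium, not isolated) | C=C[C@@H](C)[C@@H](O[Li])CC[C@H](C)C[Li] | intermediate
25 | dilithium lactolate adduct of 24 and 12 (C10 epimers, not isolated) | C=C[C@@H](C)[C@@H](O[Li])CC[C@H](C)CC1(O[Li])C[C@@H](C)[C@H](O1)CCOC(=O)N(C(C)C)C(C)C | intermediate
26 | (3R,4R,8S,11S,12R)-3,11-dihydroxy-4,8,12-trimethyl-6-oxotetradec-13-en-1-yl N,N-diisopropylcarbamate (in equilibrium with its cyclic hemiketal) | C=C[C@@H](C)[C@@H](O)CC[C@H](C)CC(=O)C[C@@H](C)[C@H](O)CCOC(=O)N(C(C)C)C(C)C | intermediate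
27 | bis-TBS ether of 26 (OTBS at C5 and C13) | C=C[C@@H](C)[C@@H](O[Si](C)(C)C(C)(C)C)CC[C@H](C)CC(=O)C[C@@H](C)[C@H](O[Si](C)(C)C(C)(C)C)CCOC(=O)N(C(C)C)C(C)C | intermediate
28 | C10 ethylene ketal (1,3-dioxolane) of 27 | C=C[C@@H](C)[C@@H](O[Si](C)(C)C(C)(C)C)CC[C@H](C)CC1(OCCO1)C[C@@H](C)[C@H](O[Si](C)(C)C(C)(C)C)CCOC(=O)N(C(C)C)C(C)C | intermediate
29 | (1S)-1-lithio derivative of 28 (lithiated carbamate, not isolated) | C=C[C@@H](C)[C@@H](O[Si](C)(C)C(C)(C)C)CC[C@H](C)CC1(OCCO1)C[C@@H](C)[C@H](O[Si](C)(C)C(C)(C)C)C[C@H]([Li])OC(=O)N(C(C)C)C(C)C | intermediate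
30 | (1S)-1-(pinacolboryl) derivative of 28 (α-carbamoyloxy boronate) | C=C[C@@H](C)[C@@H](O[Si](C)(C)C(C)(C)C)CC[C@H](C)CC1(OCCO1)C[C@@H](C)[C@H](O[Si](C)(C)C(C)(C)C)C[C@H](B2OC(C)(C)C(C)(C)O2)OC(=O)N(C(C)C)C(C)C | intermediate
31 | C2 alkyl(chloro)zirconocene from 30 (not isolated) | Cl[Zr](C1C=CC=C1)(C1C=CC=C1)CC[C@@H](C)[C@@H](O[Si](C)(C)C(C)(C)C)CC[C@H](C)CC1(OCCO1)C[C@@H](C)[C@H](O[Si](C)(C)C(C)(C)C)C[C@H](B2OC(C)(C)C(C)(C)O2)OC(=O)N(C(C)C)C(C)C | intermediate
32 | primary C2 iodide of the (1S)-α-carbamoyloxy boronate | ICC[C@@H](C)[C@@H](O[Si](C)(C)C(C)(C)C)CC[C@H](C)CC1(OCCO1)C[C@@H](C)[C@H](O[Si](C)(C)C(C)(C)C)C[C@H](B2OC(C)(C)C(C)(C)O2)OC(=O)N(C(C)C)C(C)C | intermediate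
33 | C2 alkyllithium from 32 (not isolated) | [Li]CC[C@@H](C)[C@@H](O[Si](C)(C)C(C)(C)C)CC[C@H](C)CC1(OCCO1)C[C@@H](C)[C@H](O[Si](C)(C)C(C)(C)C)C[C@H](B2OC(C)(C)C(C)(C)O2)OC(=O)N(C(C)C)C(C)C | intermediate
34 | lithium cyclic boronate complex (15-membered boracycle, B spiro to pinacol, OCb on C1; not isolated) | [Li+].CC1(C)O[B-]2(OC1(C)C)CC[C@@H](C)[C@@H](O[Si](C)(C)C(C)(C)C)CC[C@H](C)CC3(OCCO3)C[C@@H](C)[C@H](O[Si](C)(C)C(C)(C)C)C[C@H]2OC(=O)N(C(C)C)C(C)C | intermediate
35 | (1S,4R,5S,8S,12R,13R)-macrocyclic boronic ester: cyclotetradecane with Bpin at C1, Me at C4, C8, C12, OTBS at C5, C13, ethylene ketal at C10 | CC1(C)OB(OC1(C)C)[C@H]2CC[C@@H](C)[C@@H](O[Si](C)(C)C(C)(C)C)CC[C@H](C)CC3(OCCO3)C[C@@H](C)[C@H](O[Si](C)(C)C(C)(C)C)C2 | intermediate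
36 | 2-bromopropene | C=C(C)Br | starting material
37 | isopropenyllithium (not isolated) | C=C(C)[Li] | intermediate
38 | lithium isopropenyl boronate complex of 35 (not isolated) | [Li+].C=C(C)[B-]1(OC(C)(C)C(C)(C)O1)[C@H]2CC[C@@H](C)[C@@H](O[Si](C)(C)C(C)(C)C)CC[C@H](C)CC3(OCCO3)C[C@@H](C)[C@H](O[Si](C)(C)C(C)(C)C)C2 | intermediate
39 | (1S,4R,5S,8S,12R,13R)-macrocycle with isopropenyl at C1, OTBS at C5, C13, ethylene ketal at C10 | C=C(C)[C@H]1CC[C@@H](C)[C@@H](O[Si](C)(C)C(C)(C)C)CC[C@H](C)CC2(OCCO2)C[C@@H](C)[C@H](O[Si](C)(C)C(C)(C)C)C1 | intermediate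
40 | (1S,4R,5S,8S,12R,13R)-5,13-dihydroxy-4,8,12-trimethyl-1-(prop-1-en-2-yl)cyclotetradecan-10-one (target locants) | C=C(C)[C@H]1CC[C@@H](C)[C@@H](O)CC[C@H](C)CC(=O)C[C@@H](C)[C@H](O)C1 | intermediate
41 | CNP0328624.1, the 5,13-diacetate of 40 | C=C(C)[C@H]1CC[C@@H](C)[C@@H](OC(C)=O)CC[C@H](C)CC(=O)C[C@@H](C)[C@H](OC(C)=O)C1 | target

**Totals and risks**

Total step count: 17. Longest linear sequence: 14 steps (steps 1–5, then 9–17); the bromide branch is steps 6–8.

Steps most likely to fail:

Step 14 (the proposed ring contraction). t-BuLi may attack boron before exchange, the alkyllithium may form oligomeric boronates, or the macrocyclic complex may migrate sluggishly. The fallback uses known chemistry, sets out from 30 and comes back at 35. Compound 30 is treated with vinylmagnesium bromide (THF, −78 °C → rt), the established intermolecular 1,2-metalate rearrangement of α-carbamoyloxy boronates with Grignard reagents (vinyl migrates from B to C1, carbamate leaves, inversion). This gives the open-chain allylic boronic ester F1, in which C1 carries Bpin and a vinyl group. Ring-closing metathesis of the two terminal alkenes (Grubbs II, CH2Cl2, 40 °C, 1 mM) forms the 14-membered cycloalkene F2 (new C2=C3 bond, E/Z mixture). Diimide reduction of the ring alkene (2-nitrobenzenesulfonyl hydrazide, Et3N) gives 35. This detour also bypasses step 13.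

Step 9 (fragment union). Risks are messy bromine–lithium exchange on the alkoxide, enolisation of the lactone, or double addition. The fallback sets out from 12 and 23 and comes back at 27. Lactone 12 is opened with MeNHOMe·HCl/AlMe3 to the hydroxy Weinreb amide F3, which is silylated (TBSOTf, 2,6-lutidine) to the silyl ether F4. Alcohol 23 is silylated in the same way to the bromide F5. Bromine–lithium exchange of F5 (t-BuLi, Et2O, −78 °C) and addition to F4 give ketone 27 directly, the chelated tetrahedral intermediate preventing over-addition, so the dianion and the lactol are both avoided.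

Step 16 (global acid deprotection). Risks are hydration or migration of the isopropenyl group and transannular hemiketal or enol-ether formation from the free γ-hydroxy ketone. The fallback sets out from 39 and comes back at 41. TBAF (THF, rt) removes both silyl ethers with the ketal in place to give the diol F6. Acetylation (Ac2O, DMAP, pyridine) gives the diacetate F7. Mild transketalisation (PPTS, wet acetone, 50 °C) then frees the ketone and gives 41, so no free γ-hydroxy ketone is ever exposed to acid.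

**Further compounds**

F1 | step 14 | open-chain (1R)-allylic boronic ester: 30 with the C1 carbamate replaced (inversion) by vinyl | C=C[C@@H](C)[C@@H](O[Si](C)(C)C(C)(C)C)CC[C@H](C)CC1(OCCO1)C[C@@H](C)[C@H](O[Si](C)(C)C(C)(C)C)C[C@@H](B2OC(C)(C)C(C)(C)O2)C=C
F2 | step 14 | 2,3-didehydro derivative of 35 (14-membered cycloalkene, C2=C3, E/Z mixture) | CC1(C)OB(OC1(C)C)[C@H]2C=C[C@@H](C)[C@@H](O[Si](C)(C)C(C)(C)C)CC[C@H](C)CC3(OCCO3)C[C@@H](C)[C@H](O[Si](C)(C)C(C)(C)C)C2
F3 | step 9 | (3R,4R)-3-hydroxy-6-[methoxy(methyl)amino]-4-methyl-6-oxohexyl N,N-diisopropylcarbamate | CON(C)C(=O)C[C@@H](C)[C@H](O)CCOC(=O)N(C(C)C)C(C)C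
F4 | step 9 | TBS ether of F3 | CON(C)C(=O)C[C@@H](C)[C@H](O[Si](C)(C)C(C)(C)C)CCOC(=O)N(C(C)C)C(C)C
F5 | step 9 | (3R,4S,7S)-8-bromo-4-(tert-butyldimethylsilyloxy)-3,7-dimethyloct-1-ene | C=C[C@@H](C)[C@@H](O[Si](C)(C)C(C)(C)C)CC[C@H](C)CBr
F6 | step 16 | C10 ethylene ketal of 40 (5,13-diol) | C=C(C)[C@H]1CC[C@@H](C)[C@@H](O)CC[C@H](C)CC2(OCCO2)C[C@@H](C)[C@H](O)C1
F7 | step 16 | C10 ethylene ketal of 41 (5,13-diacetate) | C=C(C)[C@H]1CC[C@@H](C)[C@@H](OC(C)=O)CC[C@H](C)CC2(OCCO2)C[C@@H](C)[C@H](OC(C)=O)C1
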